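**Plan**

- Retrosynthesis: C3–Br is traced back to C3–OH (via OTf and SnMe3), the tertiary OH to its MOM ether and the ester to the acid. The ring bonds C3–C4 and C1–C5 of the resulting diosphenol are then cut together, giving a 1-lithio-1-(methoxymethoxy)vinylallene (C4, C5, C1′–C5′) and a (Z)-β-(methoxymethoxy)enamide (C1–C3 plus the octanoate chain).
- Enabling feature: the cross-conjugated 5-alkylidenecyclopent-2-en-1-one ring. The C4 carbonyl is flanked by C3 and by C5, which carries the exocyclic C5=C1′ double bond. This is the retron of a conrotatory 4π closure of a 3-oxypentadienyl cation whose allene terminus supplies C4, C5 and C1′.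
- Forward order: enamide from monomethyl azelate (2 steps); allene from (E)-pent-2-enal (4 steps, including a resolution); a one-flask acylation/electrocyclisation builds the only ring; then OH → OTf → SnMe3 → Br and MOM removal.
- Stereochemistry: C1 (S) by axis-to-centre transfer from the resolved (aR)-allene acting on the geometrically fixed (Z)-enol ether; (5Z) from outward rotation of the allene substituent during ring closure; (2′E) carried through from pent-2-enal.

Key step: step 7

Remark: ring locants are those of the target name (C1 carbinol carbon, C2 =CH, C3 C–Br, C4 C=O, C5 alkylidene carbon, C1′–C5′ the pentenylidene chain); it is assumed that the absolute configuration of the allene enantiomer collected in step 6 is assigned (for example by VCD) before use, the route requiring (aR).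

**Route**

Step 1
Reactants: 1 9-methoxy-9-oxononanoic acid (monomethyl azelate), 2 Meldrum's acid, 4 morpholine
Product: 5 methyl 11-(morpholin-4-yl)-9,11-dioxoundecanoate, via acyl Meldrum's acid 3 (not isolated)
Conditions: DCC, DMAP, CH2Cl2, 0 °C to rt; filter; then 4, toluene, 100 °C
Reagents that add atoms: none
Why: DCC-mediated C-acylation of Meldrum's acid, then thermal fragmentation of the adduct to an acylketene that is trapped by morpholine (the acyl Meldrum's acid route to β-keto amides), should leave the distal methyl ester untouched.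

Step 2
Reactants: 5 methyl 11-(morpholin-4-yl)-9,11-dioxoundecanoate
Product: 8 (9Z)-9-(methoxymethoxy)-11-(morpholin-4-yl)-11-oxoundec-9-enoic acid, via sodium enolate 6 (not isolated), via methyl ester 7 (not isolated)
Conditions: NaH, THF, 0 °C; MOMCl, 0 °C to rt; then LiOH, THF/MeOH/H2O, rt; cold 1 M HCl to pH 4
Reagents that add atoms: chloromethyl methyl ether (COCCl); lithium hydroxide ([Li+].[OH-])
Why: The chelated sodium (Z)-enolate of the β-keto amide should be O-alkylated by the hard electrophile MOMCl with retention of its U-geometry (O-alkylation of a 1,3-dicarbonyl enolate), and the methyl ester is then saponified in the same flask while the vinylogous carbamate resists hydroxide, which frees the chain terminus as an acid that can be carried as an inert carboxylate through the organolithium step.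

Step 3
Reactants: 9 (2E)-pent-2-enal
Product: 10 (3E)-1,1-dibromohexa-1,3-diene
Conditions: CBr4, PPh3, CH2Cl2, 0 °C
Reagents that add atoms: carbon tetrabromide (BrC(Br)(Br)Br)
Why: Corey–Fuchs dibromo-olefination of the aldehyde by the ylide formed in the flask from CBr4 and PPh3; the (E)-olefin is not involved.

Step 4
Reactants: 10 (3E)-1,1-dibromohexa-1,3-diene
Product: 13 (3E)-7-(methoxymethoxy)hept-3-en-5-yne, via lithium acetylide 11 (not isolated), via lithium alkoxide 12 (not isolated)
Conditions: n-BuLi (2.1 equiv), THF, −78 to 0 °C; dry (CH2O)n, 0 °C to rt; then MOMCl, DMPU, 0 °C to rt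
Reagents that add atoms: paraformaldehyde, reacting as formaldehyde (C=O); chloromethyl methyl ether (COCCl)
Why: Second stage of the Corey–Fuchs sequence: bromine–lithium exchange and Fritsch–Buttenberg–Wiechell rearrangement give the lithium acetylide, which is hydroxymethylated by formaldehyde, and the resulting alkoxide is O-alkylated by MOMCl.

Step 5
Reactants: 13 (3E)-7-(methoxymethoxy)hept-3-en-5-yne
Product: 14 racemic (4E)-1-(methoxymethoxy)hepta-1,2,4-triene
Conditions: t-BuOK (0.2 equiv), 18-crown-6 (cat.), THF, 0 °C to rt, quenched at full conversion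
Reagents that add atoms: none
Why: Base-catalysed propargyl–allenyl prototropy: the α-alkoxy propargylic C–H is removed reversibly and reprotonation at the remote terminus gives the oxygen-conjugated vinylallene, which should be favoured at equilibrium, while catalytic base, low temperature and an early quench limit further migration into the fully conjugated trienyl ether.

Step 6
Reactants: 14 racemic (4E)-1-(methoxymethoxy)hepta-1,2,4-triene
Product: 15 (aR,4E)-1-(methoxymethoxy)hepta-1,2,4-triene [(M) helicity]
Conditions: preparative HPLC, cellulose tris(3,5-dimethylphenylcarbamate) stationary phase, hexane/i-PrOH, UV detection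
Reagents that add atoms: none
Why: Chromatographic resolution: the axis of a 1,3-disubstituted allenyl ether is configurationally stable and the vinylallene chromophore allows UV-triggered collection on a polysaccharide-type chiral stationary phase; no bond is made or broken.

Step 7
Reactants: 15 (aR,4E)-1-(methoxymethoxy)hepta-1,2,4-triene, 8 (9Z)-9-(methoxymethoxy)-11-(morpholin-4-yl)-11-oxoundec-9-enoic acid
Product: 20 8-[(1S,5Z)-3-hydroxy-1-(methoxymethoxy)-4-oxo-5-[(2E)-pent-2-en-1-ylidene]cyclopent-2-en-1-yl]octanoic acid, via lithium carboxylate 16 (not isolated), via lithioallene 17 (not isolated), via tetrahedral adduct 18 (not isolated), via allenyl vinyl ketone 19 (not isolated)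
Conditions: 8, LiN(SiMe3)2 (1.0 equiv), THF, −78 °C; 15 (1.5 equiv), n-BuLi, THF, −78 °C; combine, −78 to −40 °C; HCl in (CF3)2CHOH, −78 °C; then aq. NaH2PO4 (pH 4–5)
Reagents that add atoms: none
Why: Proposed new method: lithioallene 17 adds to the morpholine amide to give the stable tetrahedral adduct 18 (bond C3–C4); on acid quench this collapses to the cross-conjugated allenyl vinyl ketone 19, whose O-protonated form is a 3-hydroxypentadienyl cation that closes between the enol-ether carbon and the central allene carbon (bond C1–C5), and the resulting alkoxy-allyl cation is discharged irreversibly by loss of the methoxymethyl group from the former allenyl oxygen to leave the diosphenol. The closest known reaction type is the allene-ether Nazarov cyclisation (cationic cyclopentannelation of 1-lithio-1-alkoxyallenes with α,β-unsaturated morpholine amides), established for β-alkyl and β-aryl enamides including axis-to-centre chirality transfer from 3-substituted allenes; new here is the β-alkoxy (vinylogous carbamate) partner, which places an oxygen on the new quaternary carbon. The five-membered ring is closed in a thermal conrotatory 4π-electrocyclic mode. The stereocentre C1 is controlled by torquoselectivity: the dienyl substituent on the allene terminus turns outward, away from the incoming carbon, so the allene axis fixes the sense of conrotation, and with the (aR) axis and the (9Z) enol ether (OMOM inside the U-shaped cation, chain outside) this sense should give (1S) together with the (5Z) alkylidene. The step needs chemoselective 1,2-addition at the amide, which is secured by carrying the acid as its lithium carboxylate, by the chelated morpholine adduct that cannot over-add, and by −78 °C to suppress γ-deprotonation. It also needs ring closure faster than hydrolysis or rotation of the enol-ether terminus and retention of the kinetic (5Z) geometry, which are secured by the strain release of the allene, by the match of the nucleophilic α-alkoxyallene terminus with the oxocarbenium-like enol-ether carbon, and by a cold, non-nucleophilic acid quench.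

Step 8
Reactants: 20 8-[(1S,5Z)-3-hydroxy-1-(methoxymethoxy)-4-oxo-5-[(2E)-pent-2-en-1-ylidene]cyclopent-2-en-1-yl]octanoic acid
Product: 21 methyl 8-[(1S,5Z)-3-hydroxy-1-(methoxymethoxy)-4-oxo-5-[(2E)-pent-2-en-1-ylidene]cyclopent-2-en-1-yl]octanoate
Conditions: Me3SiCHN2 (1.05 equiv), toluene/MeOH, −10 °C
Reagents that add atoms: trimethylsilyldiazomethane (C[Si](C)(C)C=[N+]=[N-])
Why: Esterification with a diazoalkane: the carboxylic acid should be methylated far faster than the much less acidic diosphenol hydroxyl when one equivalent is used in the cold.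

Step 9
Reactants: 21 methyl 8-[(1S,5Z)-3-hydroxy-1-(methoxymethoxy)-4-oxo-5-[(2E)-pent-2-en-1-ylidene]cyclopent-2-en-1-yl]octanoate
Product: 22 methyl 8-[(1S,5Z)-1-(methoxymethoxy)-4-oxo-5-[(2E)-pent-2-en-1-ylidene]-3-[(trifluoromethanesulfonyl)oxy]cyclopent-2-en-1-yl]octanoate
Conditions: PhNTf2, i-Pr2NEt, DMAP (cat.), CH2Cl2, 0 °C to rt
Reagents that add atoms: N-phenylbis(trifluoromethanesulfonimide) (O=S(=O)(N(c1ccccc1)S(=O)(=O)C(F)(F)F)C(F)(F)F)
Why: Enol triflate formation at the acidic diosphenol hydroxyl, the only free hydroxyl in the molecule, under mild amine-base conditions that should not disturb the (5Z) dienone.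

Step 10
Reactants: 22 methyl 8-[(1S,5Z)-1-(methoxymethoxy)-4-oxo-5-[(2E)-pent-2-en-1-ylidene]-3-[(trifluoromethanesulfonyl)oxy]cyclopent-2-en-1-yl]octanoate
Product: 23 methyl 8-[(1S,5Z)-1-(methoxymethoxy)-4-oxo-5-[(2E)-pent-2-en-1-ylidene]-3-(trimethylstannyl)cyclopent-2-en-1-yl]octanoate
Conditions: Me6Sn2, Pd(PPh3)4 (5 mol %), LiCl, THF, 60 °C
Reagents that add atoms: hexamethylditin (C[Sn](C)(C)[Sn](C)(C)C)
Why: Zerovalent palladium inserts into the activated α-keto enol triflate and transmetalation with the distannane gives the alkenylstannane (Stille-type stannylation), the position being fixed by the triflate.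

Step 11
Reactants: 23 methyl 8-[(1S,5Z)-1-(methoxymethoxy)-4-oxo-5-[(2E)-pent-2-en-1-ylidene]-3-(trimethylstannyl)cyclopent-2-en-1-yl]octanoate
Product: 24 methyl 8-[(1S,5Z)-3-bromo-1-(methoxymethoxy)-4-oxo-5-[(2E)-pent-2-en-1-ylidene]cyclopent-2-en-1-yl]octanoate
Conditions: NBS, CH2Cl2, 0 °C, dark
Reagents that add atoms: N-bromosuccinimide (BrN1C(=O)CCC1=O)
Why: Ipso-bromodestannylation of an alkenylstannane is much faster than electrophilic attack on the electron-poor dienone, so bromine should enter only at C3.

Step 12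
Reactants: 24 methyl 8-[(1S,5Z)-3-bromo-1-(methoxymethoxy)-4-oxo-5-[(2E)-pent-2-en-1-ylidene]cyclopent-2-en-1-yl]octanoate
Product: 26 methyl 8-[(1S,5Z)-3-bromo-1-hydroxy-4-oxo-5-[(2E)-pent-2-en-1-ylidene]cyclopent-2-en-1-yl]octanoate, via bromomethyl ether 25 (not isolated)
Conditions: Me2BBr, CH2Cl2, −78 °C; then aq. NaHCO3, THF, 0 °C
Reagents that add atoms: none
Why: Dimethylboron bromide cleaves methoxymethyl ethers, tertiary ones included, at −78 °C through the bromomethyl ether, which is hydrolysed on bicarbonate work-up; the ester, alkenyl bromide and dienone should tolerate this, and the C1–O bond is not broken, so (1S) is kept.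

**Compound list**

1 | 9-methoxy-9-oxononanoic acid (monomethyl azelate) | COC(=O)CCCCCCCC(=O)O | starting material
2 | Meldrum's acid (2,2-dimethyl-1,3-dioxane-4,6-dione) | CC1(C)OC(=O)CC(=O)O1 | starting material
3 | methyl 9-(2,2-dimethyl-4,6-dioxo-1,3-dioxan-5-yl)-9-oxononanoate (acyl Meldrum's acid) | COC(=O)CCCCCCCC(=O)C1C(=O)OC(C)(C)OC1=O | intermediate (not isolated)
4 | morpholine | C1COCCN1 | starting material
5 | methyl 11-(morpholin-4-yl)-9,11-dioxoundecanoate | COC(=O)CCCCCCCC(=O)CC(=O)N1CCOCC1 | intermediate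
6 | sodium (2Z)-11-methoxy-1-(morpholin-4-yl)-1,11-dioxoundec-2-en-3-olate (sodium enolate of 5) | COC(=O)CCCCCCC/C(O[Na])=C/C(=O)N1CCOCC1 | intermediate (not isolated)
7 | methyl (9Z)-9-(methoxymethoxy)-11-(morpholin-4-yl)-11-oxoundec-9-enoate | COC(=O)CCCCCCC/C(OCOC)=C/C(=O)N1CCOCC1 | intermediate (not isolated)
8 | (9Z)-9-(methoxymethoxy)-11-(morpholin-4-yl)-11-oxoundec-9-enoic acid | OC(=O)CCCCCCC/C(OCOC)=C/C(=O)N1CCOCC1 | intermediate
9 | (2E)-pent-2-enal | CC/C=C/C=O | starting material
10 | (3E)-1,1-dibromohexa-1,3-diene | CC/C=C/C=C(Br)Br | intermediate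
11 | lithium (3E)-hex-3-en-1-yn-1-ide | CC/C=C/C#C[Li] | intermediate (not isolated)
12 | lithium (4E)-hept-4-en-2-yn-1-olate | CC/C=C/C#CCO[Li] | intermediate (not isolated)
13 | (3E)-7-(methoxymethoxy)hept-3-en-5-yne | CC/C=C/C#CCOCOC | intermediate
14 | racemic (4E)-1-(methoxymethoxy)hepta-1,2,4-triene | CC/C=C/C=C=COCOC | intermediate
15 | (aR,4E)-1-(methoxymethoxy)hepta-1,2,4-triene | [H]C(OCOC)=[C@@]=C([H])/C=C/CC | intermediate
16 | lithium (9Z)-9-(methoxymethoxy)-11-(morpholin-4-yl)-11-oxoundec-9-enoate | [Li]OC(=O)CCCCCCC/C(OCOC)=C/C(=O)N1CCOCC1 | intermediate (not isolated)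
17 | [(aR,4E)-1-(methoxymethoxy)hepta-1,2,4-trien-1-yl]lithium | [Li]C(OCOC)=[C@@]=C([H])/C=C/CC | intermediate (not isolated)
18 | dilithium salt of (9Z,15E)-11-hydroxy-9,12-bis(methoxymethoxy)-11-(morpholin-4-yl)octadeca-9,12,13,15-tetraenoic acid, allene axis (aR), C11 unassigned | [Li]OC(=O)CCCCCCC/C(OCOC)=C/C(O[Li])(N1CCOCC1)C(OCOC)=[C@@]=C([H])/C=C/CC | intermediate (not isolated)
19 | (9Z,15E)-9,12-bis(methoxymethoxy)-11-oxooctadeca-9,12,13,15-tetraenoic acid, allene axis (aR) | OC(=O)CCCCCCC/C(OCOC)=C/C(=O)C(OCOC)=[C@@]=C([H])/C=C/CC | intermediate (not isolated)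
20 | 8-[(1S,5Z)-3-hydroxy-1-(methoxymethoxy)-4-oxo-5-[(2E)-pent-2-en-1-ylidene]cyclopent-2-en-1-yl]octanoic acid | CC/C=C/C=C1\C(=O)C(O)=C[C@@]1(OCOC)CCCCCCCC(=O)O | intermediate
21 | methyl 8-[(1S,5Z)-3-hydroxy-1-(methoxymethoxy)-4-oxo-5-[(2E)-pent-2-en-1-ylidene]cyclopent-2-en-1-yl]octanoate | CC/C=C/C=C1\C(=O)C(O)=C[C@@]1(OCOC)CCCCCCCC(=O)OC | intermediate
22 | methyl 8-[(1S,5Z)-1-(methoxymethoxy)-4-oxo-5-[(2E)-pent-2-en-1-ylidene]-3-[(trifluoromethanesulfonyl)oxy]cyclopent-2-en-1-yl]octanoate | CC/C=C/C=C1\C(=O)C(OS(=O)(=O)C(F)(F)F)=C[C@@]1(OCOC)CCCCCCCC(=O)OC | intermediate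
23 | methyl 8-[(1S,5Z)-1-(methoxymethoxy)-4-oxo-5-[(2E)-pent-2-en-1-ylidene]-3-(trimethylstannyl)cyclopent-2-en-1-yl]octanoate | CC/C=C/C=C1\C(=O)C([Sn](C)(C)C)=C[C@@]1(OCOC)CCCCCCCC(=O)OC | intermediate
24 | methyl 8-[(1S,5Z)-3-bromo-1-(methoxymethoxy)-4-oxo-5-[(2E)-pent-2-en-1-ylidene]cyclopent-2-en-1-yl]octanoate | CC/C=C/C=C1\C(=O)C(Br)=C[C@@]1(OCOC)CCCCCCCC(=O)OC | intermediate
25 | methyl 8-[(1S,5Z)-3-bromo-1-(bromomethoxy)-4-oxo-5-[(2E)-pent-2-en-1-ylidene]cyclopent-2-en-1-yl]octanoate | CC/C=C/C=C1\C(=O)C(Br)=C[C@@]1(OCBr)CCCCCCCC(=O)OC | intermediate (not isolated)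
26 | methyl 8-[(1S,5Z)-3-bromo-1-hydroxy-4-oxo-5-[(2E)-pent-2-en-1-ylidene]cyclopent-2-en-1-yl]octanoate | CC/C=C/C=C1\C(=O)C(Br)=C[C@@]1(O)CCCCCCCC(=O)OC | target

**Step count and risks**

Total: 12 steps. Longest linear sequence: 10 steps (steps 3 to 12, from (2E)-pent-2-enal).

Steps most likely to fail:

1. Step 7 (the proposed new method). What may go wrong: sluggish 1,2-addition at the vinylogous carbamate with competing γ-deprotonation; hydrolysis of the enol ether, or rotation about its C=C bond in the cation, before ring closure, which would erode the axis-to-centre transfer; isomerisation of the kinetic (5Z) olefin. The fallback uses known chemistry throughout, closes the ring by olefin metathesis and attaches the side chain last by aldol condensation; it sets out from 1 and 9 and comes back at 26. Acid 1 is converted with (COCl)2 and catalytic DMF into methyl 9-chloro-9-oxononanoate F1. Barbier double allylation (allyl bromide, Zn, THF, 0 °C) gives methyl 9-hydroxy-9-(prop-2-en-1-yl)dodec-11-enoate F2. Ring-closing metathesis (second-generation Grubbs catalyst, CH2Cl2, 40 °C) gives methyl 8-(1-hydroxycyclopent-3-en-1-yl)octanoate F3. Allylic oxidation of the symmetrical cyclopentene (CrO3·3,5-dimethylpyrazole, CH2Cl2, −20 °C) gives racemic methyl 8-(1-hydroxy-4-oxocyclopent-2-en-1-yl)octanoate F4. Addition of Br2 (CH2Cl2, 0 °C) gives methyl 8-(2,3-dibromo-1-hydroxy-4-oxocyclopentyl)octanoate F5, which loses HBr with Et3N to give racemic methyl 8-(3-bromo-1-hydroxy-4-oxocyclopent-2-en-1-yl)octanoate F6. Aldol addition of its dianion (LiN(i-Pr)2, 2.1 equiv, THF, −78 °C) to 9 gives methyl 8-[3-bromo-1-hydroxy-5-[(2E)-1-hydroxypent-2-en-1-yl]-4-oxocyclopent-2-en-1-yl]octanoate F7. Selective mesylation of the secondary alcohol (MsCl, Et3N) gives methyl 8-[3-bromo-1-hydroxy-5-[(2E)-1-(methanesulfonyloxy)pent-2-en-1-yl]-4-oxocyclopent-2-en-1-yl]octanoate F8, and elimination with DBU should give racemic methyl 8-[(5Z)-3-bromo-1-hydroxy-4-oxo-5-[(2E)-pent-2-en-1-ylidene]cyclopent-2-en-1-yl]octanoate F9 together with its (5E) isomer. The (5Z) isomer is separated on silica and its enantiomers are resolved by HPLC on a chiral stationary phase to give 26.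

2. Step 6. What may go wrong: incomplete separation of the enantiomers of a small, weakly polar allenyl ether, evaporative loss on recovery, or erosion of the axis on storage. The fallback postpones the resolution to a polar, UV-active stage; it sets out from 14 and comes back at 21. Racemic 14 is lithiated to racemic [(4E)-1-(methoxymethoxy)hepta-1,2,4-trien-1-yl]lithium F10 and taken through step 7, by way of the racemic dilithium hemiaminal adduct corresponding to 18 F11 and racemic (9Z,15E)-9,12-bis(methoxymethoxy)-11-oxooctadeca-9,12,13,15-tetraenoic acid F12, to racemic 8-[(5Z)-3-hydroxy-1-(methoxymethoxy)-4-oxo-5-[(2E)-pent-2-en-1-ylidene]cyclopent-2-en-1-yl]octanoic acid F13. Step 8 then gives the racemic methyl ester, methyl 8-[(5Z)-3-hydroxy-1-(methoxymethoxy)-4-oxo-5-[(2E)-pent-2-en-1-ylidene]cyclopent-2-en-1-yl]octanoate F14, whose enantiomers are separated by preparative HPLC or SFC on a chiral stationary phase to give 21.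

3. Step 10. What may go wrong: coupling of the stannane formed with unreacted triflate, protodestannylation, or thermal Z-to-E isomerisation of the exocyclic olefin at 60 °C. The fallback avoids tin altogether by direct nickel-catalysed exchange of the enol triflate for bromide (Ni(cod)2 as the zerovalent nickel catalyst, LiBr, DMA/THF, rt); it sets out from 22 and comes back at 24, replacing steps 10 and 11.

**Further compounds**

F1 | step 7 | methyl 9-chloro-9-oxononanoate | COC(=O)CCCCCCCC(Cl)=O
F2 | step 7 | methyl 9-hydroxy-9-(prop-2-en-1-yl)dodec-11-enoate | COC(=O)CCCCCCCC(O)(CC=C)CC=C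
F3 | step 7 | methyl 8-(1-hydroxycyclopent-3-en-1-yl)octanoate | COC(=O)CCCCCCCC1(O)CC=CC1
F4 | step 7 | racemic methyl 8-(1-hydroxy-4-oxocyclopent-2-en-1-yl)octanoate | COC(=O)CCCCCCCC1(O)CC(=O)C=C1
F5 | step 7 | methyl 8-(2,3-dibromo-1-hydroxy-4-oxocyclopentyl)octanoate | COC(=O)CCCCCCCC1(O)CC(=O)C(Br)C1Br
F6 | step 7 | racemic methyl 8-(3-bromo-1-hydroxy-4-oxocyclopent-2-en-1-yl)octanoate | COC(=O)CCCCCCCC1(O)CC(=O)C(Br)=C1
F7 | step 7 | methyl 8-[3-bromo-1-hydroxy-5-[(2E)-1-hydroxypent-2-en-1-yl]-4-oxocyclopent-2-en-1-yl]octanoate | CC/C=C/C(O)C1C(=O)C(Br)=CC1(O)CCCCCCCC(=O)OC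
F8 | step 7 | methyl 8-[3-bromo-1-hydroxy-5-[(2E)-1-(methanesulfonyloxy)pent-2-en-1-yl]-4-oxocyclopent-2-en-1-yl]octanoate | CC/C=C/C(OS(C)(=O)=O)C1C(=O)C(Br)=CC1(O)CCCCCCCC(=O)OC
F9 | step 7 | racemic methyl 8-[(5Z)-3-bromo-1-hydroxy-4-oxo-5-[(2E)-pent-2-en-1-ylidene]cyclopent-2-en-1-yl]octanoate | CC/C=C/C=C1\C(=O)C(Br)=CC1(O)CCCCCCCC(=O)OC
F10 | step 6 | racemic [(4E)-1-(methoxymethoxy)hepta-1,2,4-trien-1-yl]lithium | [Li]C(OCOC)=C=C/C=C/CC
F11 | step 6 | racemic dilithium salt of (9Z,15E)-11-hydroxy-9,12-bis(methoxymethoxy)-11-(morpholin-4-yl)octadeca-9,12,13,15-tetraenoic acid | [Li]OC(=O)CCCCCCC/C(OCOC)=C/C(O[Li])(N1CCOCC1)C(OCOC)=C=C/C=C/CC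
F12 | step 6 | racemic (9Z,15E)-9,12-bis(methoxymethoxy)-11-oxooctadeca-9,12,13,15-tetraenoic acid | OC(=O)CCCCCCC/C(OCOC)=C/C(=O)C(OCOC)=C=C/C=C/CC
F13 | step 6 | racemic 8-[(5Z)-3-hydroxy-1-(methoxymethoxy)-4-oxo-5-[(2E)-pent-2-en-1-ylidene]cyclopent-2-en-1-yl]octanoic acid | CC/C=C/C=C1\C(=O)C(O)=CC1(OCOC)CCCCCCCC(=O)O
F14 | step 6 | racemic methyl 8-[(5Z)-3-hydroxy-1-(methoxymethoxy)-4-oxo-5-[(2E)-pent-2-en-1-ylidene]cyclopent-2-en-1-yl]octanoate | CC/C=C/C=C1\C(=O)C(O)=CC1(OCOC)CCCCCCCC(=O)OC
F0 | step 10 | none | none
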